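## Retrosynthetic overview

- The target is made by desilylation of its allylic TBS ether. The aryl ketone is unmasked only two mild steps from the end, by oxidation of a benzylic alcohol, so that the enolisable α-aryloxy stereocenter is never exposed to base as a ketone.
- The (E)-3-hydroxypropenyl side chain comes from Suzuki coupling of an aryl bromide with an (E)-alkenylboronate made from propargyl alcohol.
- The C-methyl group comes from a CH2OH group (tosylate, then hydride) of a 1,3-diol obtained by reductive removal of an Evans auxiliary.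
- The key C–C bond, ArCH(OH)–CH(OAr'), comes from a boron-mediated Evans syn-aldol between 3,4,5-trimethoxybenzaldehyde and the N-(aryloxyacetyl)oxazolidinone derived from 4-bromo-2,6-dimethoxyphenol. The auxiliary sets the aryloxy-bearing stereocenter.
- No ring is formed in the route. Both benzene rings are bought, and the oxazolidinone ring of the auxiliary is bought and later released.

Assumption: salts formed only by proton transfer (phenoxide, carboxylate, alkoxide) are not counted as separate compounds; the descriptor of the aryloxy-bearing carbon changes along the route (S in 11, R from 13 on) only through CIP priority changes, never by inversion.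

## Route

Step 1
Reactants: 1 4-bromo-2,6-dimethoxyphenol; 2 ethyl bromoacetate
Product: 3 ethyl 2-(4-bromo-2,6-dimethoxyphenoxy)acetate
Conditions: K2CO3, acetone, reflux
Reagents that add atoms: none
Why: Williamson ether synthesis, in which the phenoxide displaces the activated primary bromide by SN2 while the aryl bromide is inert.

Step 2
Reactants: 3 ethyl 2-(4-bromo-2,6-dimethoxyphenoxy)acetate
Product: 4 2-(4-bromo-2,6-dimethoxyphenoxy)acetic acid
Conditions: LiOH·H2O, THF/H2O (3:1), rt; then 1 M HCl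
Reagents that add atoms: lithium hydroxide, [Li+].[OH-]
Why: Saponification of an unhindered ethyl ester is fast at room temperature and touches neither the aryl ether nor the aryl bromide.

Step 3
Reactants: 4 2-(4-bromo-2,6-dimethoxyphenoxy)acetic acid; 5 (S)-4-benzyl-1,3-oxazolidin-2-one
Product: 7 (S)-4-benzyl-3-[2-(4-bromo-2,6-dimethoxyphenoxy)acetyl]-1,3-oxazolidin-2-one, via mixed pivalic anhydride 6 (not isolated)
Conditions: PivCl, Et3N, THF, −20 °C; then LiCl, 5, −20 °C → rt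
Reagents that add atoms: none
Why: N-acylation of the Evans auxiliary through a mixed anhydride (pivaloyl chloride supplies the pivaloyl group of 6), the oxazolidinone attacking the less hindered acyl carbon; the α-carbon is CH2, so nothing can epimerise.

Step 4
Reactants: 7 (S)-4-benzyl-3-[2-(4-bromo-2,6-dimethoxyphenoxy)acetyl]-1,3-oxazolidin-2-one; 8 3,4,5-trimethoxybenzaldehyde
Product: 11 (S)-4-benzyl-3-[(2S,3R)-2-(4-bromo-2,6-dimethoxyphenoxy)-3-hydroxy-3-(3,4,5-trimethoxyphenyl)propanoyl]-1,3-oxazolidin-2-one, via boron Z-enolate 9 (not isolated), via boron aldolate 10 (not isolated)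
Conditions: Bu2BOTf, Et3N, CH2Cl2, −78 → 0 °C; then 8, −78 → 0 °C; then pH 7 buffer (NaH2PO4/Na2HPO4), MeOH, 30% H2O2, 0 °C
Reagents that add atoms: none
Why: Evans syn-aldol reaction, in which the Z-boron enolate (Bu2B from Bu2BOTf) reacts through a Zimmerman–Traxler chair on the face opposite the benzyl group, setting the aryloxy carbon as S (the carbon that is R in the target) and the carbinol carbon as R.

Step 5
Reactants: 11 (S)-4-benzyl-3-[(2S,3R)-2-(4-bromo-2,6-dimethoxyphenoxy)-3-hydroxy-3-(3,4,5-trimethoxyphenyl)propanoyl]-1,3-oxazolidin-2-one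
Product: 13 (1R,2R)-2-(4-bromo-2,6-dimethoxyphenoxy)-1-(3,4,5-trimethoxyphenyl)propane-1,3-diol, via hydroxy aldehyde 12 (not isolated)
Conditions: NaBH4, THF/H2O (4:1), 0 °C → rt
Reagents that add atoms: none
Why: Reductive cleavage of the imide by borohydride attacks the exocyclic carbonyl, releases the auxiliary for recovery and reduces the aldehyde formed to the primary alcohol without touching either stereocenter.

Step 6
Reactants: 13 (1R,2R)-2-(4-bromo-2,6-dimethoxyphenoxy)-1-(3,4,5-trimethoxyphenyl)propane-1,3-diol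
Product: 14 (2R,3R)-2-(4-bromo-2,6-dimethoxyphenoxy)-3-hydroxy-3-(3,4,5-trimethoxyphenyl)propyl 4-methylbenzenesulfonate
Conditions: TsCl (1.1 equiv), pyridine, CH2Cl2, 0 °C
Reagents that add atoms: p-toluenesulfonyl chloride, Cc1ccc(cc1)S(Cl)(=O)=O
Why: Selective sulfonylation, since the unhindered primary hydroxyl reacts much faster than the hindered secondary benzylic one at 0 °C.

Step 7
Reactants: 14 (2R,3R)-2-(4-bromo-2,6-dimethoxyphenoxy)-3-hydroxy-3-(3,4,5-trimethoxyphenyl)propyl 4-methylbenzenesulfonate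
Product: 15 (1R,2R)-2-(4-bromo-2,6-dimethoxyphenoxy)-1-(3,4,5-trimethoxyphenyl)propan-1-ol
Conditions: LiEt3BH (3.5 equiv), THF, 0 °C → rt; aq. NH4Cl
Reagents that add atoms: none
Why: SN2 hydride displacement of the primary tosylate by LiEt3BH gives the methyl group without involving the stereocenters, and the aryl bromide is inert at this temperature.

Step 8
Reactants: 16 prop-2-yn-1-ol
Product: 17 tert-butyldimethyl(prop-2-yn-1-yloxy)silane
Conditions: TBSCl, imidazole, CH2Cl2, 0 °C → rt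
Reagents that add atoms: tert-butyldimethylsilyl chloride, CC(C)(C)[Si](C)(C)Cl
Why: Standard imidazole-promoted silylation of a primary alcohol.

Step 9
Reactants: 17 tert-butyldimethyl(prop-2-yn-1-yloxy)silane
Product: 18 (E)-tert-butyldimethyl{[3-(4,4,5,5-tetramethyl-1,3,2-dioxaborolan-2-yl)prop-2-en-1-yl]oxy}silane
Conditions: pinacolborane, Cp2Zr(H)Cl (5 mol %), Et3N (10 mol %), neat, 60 °C
Reagents that add atoms: pinacolborane, CC1(C)OBOC1(C)C
Why: Zirconium-catalysed hydroboration of a terminal alkyne adds H–B syn and anti-Markovnikov, giving only the E-alkenylboronate.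

Step 10
Reactants: 15 (1R,2R)-2-(4-bromo-2,6-dimethoxyphenoxy)-1-(3,4,5-trimethoxyphenyl)propan-1-ol; 18 (E)-tert-butyldimethyl{[3-(4,4,5,5-tetramethyl-1,3,2-dioxaborolan-2-yl)prop-2-en-1-yl]oxy}silane
Product: 19 (1R,2R)-2-{4-[(E)-3-(tert-butyldimethylsilyloxy)prop-1-en-1-yl]-2,6-dimethoxyphenoxy}-1-(3,4,5-trimethoxyphenyl)propan-1-ol
Conditions: Pd(dppf)Cl2 (5 mol %), K2CO3, 1,4-dioxane/H2O (5:1), 80 °C
Reagents that add atoms: none
Why: Suzuki–Miyaura cross-coupling proceeds with retention of alkene geometry, so the E side chain is installed at the unhindered aryl bromide while the free secondary alcohol and both stereocenters are untouched.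

Step 11
Reactants: 19 (1R,2R)-2-{4-[(E)-3-(tert-butyldimethylsilyloxy)prop-1-en-1-yl]-2,6-dimethoxyphenoxy}-1-(3,4,5-trimethoxyphenyl)propan-1-ol
Product: 20 (R)-2-{4-[(E)-3-(tert-butyldimethylsilyloxy)prop-1-en-1-yl]-2,6-dimethoxyphenoxy}-1-(3,4,5-trimethoxyphenyl)propan-1-one
Conditions: Dess–Martin periodinane (1.3 equiv), pyridine, CH2Cl2, 0 °C → rt
Reagents that add atoms: none
Why: Dess–Martin oxidation turns the only free hydroxyl into the aryl ketone under near-neutral, non-enolising conditions, so the adjacent aryloxy stereocenter (R, as in the target) is kept.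

Step 12
Reactants: 20 (R)-2-{4-[(E)-3-(tert-butyldimethylsilyloxy)prop-1-en-1-yl]-2,6-dimethoxyphenoxy}-1-(3,4,5-trimethoxyphenyl)propan-1-one
Product: 21 (R)-2-{4-[(E)-3-hydroxyprop-1-en-1-yl]-2,6-dimethoxyphenoxy}-1-(3,4,5-trimethoxyphenyl)propan-1-one (CNP0171423.1)
Conditions: HF·pyridine, pyridine, THF, 0 °C → rt
Reagents that add atoms: none
Why: Buffered fluoride desilylation frees the allylic alcohol under weakly acidic conditions that neither enolise the α-aryloxy ketone nor ionise the electron-rich cinnamyl alcohol.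

## Compound list

1 | 4-bromo-2,6-dimethoxyphenol | COc1cc(Br)cc(OC)c1O | starting material
2 | ethyl bromoacetate | CCOC(=O)CBr | starting material
3 | ethyl 2-(4-bromo-2,6-dimethoxyphenoxy)acetate | CCOC(=O)COc1c(OC)cc(Br)cc1OC | intermediate
4 | 2-(4-bromo-2,6-dimethoxyphenoxy)acetic acid | OC(=O)COc1c(OC)cc(Br)cc1OC | intermediate
5 | (S)-4-benzyl-1,3-oxazolidin-2-one | O=C1N[C@@H](Cc2ccccc2)CO1 | starting material
6 | 2-(4-bromo-2,6-dimethoxyphenoxy)acetic pivalic anhydride | CC(C)(C)C(=O)OC(=O)COc1c(OC)cc(Br)cc1OC | intermediate (not isolated)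
7 | (S)-4-benzyl-3-[2-(4-bromo-2,6-dimethoxyphenoxy)acetyl]-1,3-oxazolidin-2-one | O=C1OC[C@H](Cc2ccccc2)N1C(=O)COc1c(OC)cc(Br)cc1OC | intermediate
8 | 3,4,5-trimethoxybenzaldehyde | COc1cc(C=O)cc(OC)c1OC | starting material
9 | dibutylboron Z-enolate of 7 | CCCCB(CCCC)O/C(=C\Oc1c(OC)cc(Br)cc1OC)N1[C@@H](Cc2ccccc2)COC1=O | intermediate (not isolated)
10 | dibutylboron aldolate of 11 | CCCCB(CCCC)O[C@H](c1cc(OC)c(OC)c(OC)c1)[C@H](Oc1c(OC)cc(Br)cc1OC)C(=O)N1[C@@H](Cc2ccccc2)COC1=O | intermediate (not isolated)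
11 | (S)-4-benzyl-3-[(2S,3R)-2-(4-bromo-2,6-dimethoxyphenoxy)-3-hydroxy-3-(3,4,5-trimethoxyphenyl)propanoyl]-1,3-oxazolidin-2-one | O=C1OC[C@H](Cc2ccccc2)N1C(=O)[C@@H](Oc1c(OC)cc(Br)cc1OC)[C@H](O)c1cc(OC)c(OC)c(OC)c1 | intermediate
12 | (2S,3R)-2-(4-bromo-2,6-dimethoxyphenoxy)-3-hydroxy-3-(3,4,5-trimethoxyphenyl)propanal | O=C[C@@H](Oc1c(OC)cc(Br)cc1OC)[C@H](O)c1cc(OC)c(OC)c(OC)c1 | intermediate (not isolated)
13 | (1R,2R)-2-(4-bromo-2,6-dimethoxyphenoxy)-1-(3,4,5-trimethoxyphenyl)propane-1,3-diol | OC[C@@H](Oc1c(OC)cc(Br)cc1OC)[C@H](O)c1cc(OC)c(OC)c(OC)c1 | intermediate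
14 | (2R,3R)-2-(4-bromo-2,6-dimethoxyphenoxy)-3-hydroxy-3-(3,4,5-trimethoxyphenyl)propyl 4-methylbenzenesulfonate | Cc1ccc(cc1)S(=O)(=O)OC[C@@H](Oc1c(OC)cc(Br)cc1OC)[C@H](O)c1cc(OC)c(OC)c(OC)c1 | intermediate
15 | (1R,2R)-2-(4-bromo-2,6-dimethoxyphenoxy)-1-(3,4,5-trimethoxyphenyl)propan-1-ol | C[C@@H](Oc1c(OC)cc(Br)cc1OC)[C@H](O)c1cc(OC)c(OC)c(OC)c1 | intermediate
16 | prop-2-yn-1-ol | C#CCO | starting material
17 | tert-butyldimethyl(prop-2-yn-1-yloxy)silane | C#CCO[Si](C)(C)C(C)(C)C | intermediate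
18 | (E)-tert-butyldimethyl{[3-(4,4,5,5-tetramethyl-1,3,2-dioxaborolan-2-yl)prop-2-en-1-yl]oxy}silane | CC(C)(C)[Si](C)(C)OC/C=C/B1OC(C)(C)C(C)(C)O1 | intermediate
19 | (1R,2R)-2-{4-[(E)-3-(tert-butyldimethylsilyloxy)prop-1-en-1-yl]-2,6-dimethoxyphenoxy}-1-(3,4,5-trimethoxyphenyl)propan-1-ol | C[C@@H](Oc1c(OC)cc(/C=C/CO[Si](C)(C)C(C)(C)C)cc1OC)[C@H](O)c1cc(OC)c(OC)c(OC)c1 | intermediate
20 | (R)-2-{4-[(E)-3-(tert-butyldimethylsilyloxy)prop-1-en-1-yl]-2,6-dimethoxyphenoxy}-1-(3,4,5-trimethoxyphenyl)propan-1-one | C[C@@H](Oc1c(OC)cc(/C=C/CO[Si](C)(C)C(C)(C)C)cc1OC)C(=O)c1cc(OC)c(OC)c(OC)c1 | intermediate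
21 | (R)-2-{4-[(E)-3-hydroxyprop-1-en-1-yl]-2,6-dimethoxyphenoxy}-1-(3,4,5-trimethoxyphenyl)propan-1-one | COc1cc(C(=O)[C@@H](C)Oc2c(OC)cc(/C=C/CO)cc2OC)cc(OC)c1OC | target

## Summary

Total step count: 12. Longest linear sequence: 10 steps (steps 1–7 and 10–12, from compound 1); steps 8 and 9 form a two-step side branch.

Three steps most likely to fail:

**Step 4 (aldol: selectivity or conversion with the hindered aryloxyacetyl imide and the electron-rich aldehyde).** The fallback sets out from compound 1 and comes back to the route at compound 20. Phenol 1 is coupled with commercial ethyl (S)-lactate under Mitsunobu conditions (PPh3, DIAD, THF, 0 °C → rt), which inverts the lactate carbon and gives ethyl (R)-2-(4-bromo-2,6-dimethoxyphenoxy)propanoate F1. Reduction with i-Bu2AlH in CH2Cl2 at −78 °C gives (R)-2-(4-bromo-2,6-dimethoxyphenoxy)propanal F2, which is used cold and crude. It is added to commercial 3,4,5-(MeO)3C6H2MgBr in THF at −78 °C, giving alcohol 15 mixed with its C-1 epimer (1S,2R)-2-(4-bromo-2,6-dimethoxyphenoxy)-1-(3,4,5-trimethoxyphenyl)propan-1-ol F3. The mixture is taken through the conditions of steps 10 and 11 unchanged, the epimer passing through (1S,2R)-2-{4-[(E)-3-(tert-butyldimethylsilyloxy)prop-1-en-1-yl]-2,6-dimethoxyphenoxy}-1-(3,4,5-trimethoxyphenyl)propan-1-ol F4. Both epimers converge on ketone 20 because C-1 becomes the carbonyl carbon.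

**Step 7 (hydride displacement next to a free benzylic alkoxide: oxetane formation or sluggish reduction).** The fallback sets out from compound 11 and comes back at compound 15. The aldol hydroxyl is capped first (TBSOTf, 2,6-lutidine, CH2Cl2, −78 → 0 °C) to give (S)-4-benzyl-3-[(2S,3R)-2-(4-bromo-2,6-dimethoxyphenoxy)-3-(tert-butyldimethylsilyloxy)-3-(3,4,5-trimethoxyphenyl)propanoyl]-1,3-oxazolidin-2-one F5. LiBH4 in wet Et2O at 0 °C removes the auxiliary to give (2R,3R)-2-(4-bromo-2,6-dimethoxyphenoxy)-3-(tert-butyldimethylsilyloxy)-3-(3,4,5-trimethoxyphenyl)propan-1-ol F6. TsCl and pyridine give (2R,3R)-2-(4-bromo-2,6-dimethoxyphenoxy)-3-(tert-butyldimethylsilyloxy)-3-(3,4,5-trimethoxyphenyl)propyl 4-methylbenzenesulfonate F7. LiEt3BH in THF then gives [(1R,2R)-2-(4-bromo-2,6-dimethoxyphenoxy)-1-(3,4,5-trimethoxyphenyl)propoxy](tert-butyl)dimethylsilane F8, in which no alkoxide can compete. TBAF in THF returns alcohol 15.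

**Step 10 (Suzuki coupling of an electron-rich aryl bromide; protodeboronation or silyl loss in hot aqueous base).** The fallback sets out from compound 15 and comes back at compound 19. A Heck reaction of 15 with methyl acrylate (Pd(OAc)2, P(o-tol)3, Et3N, DMF, 100 °C) gives methyl (E)-3-(4-{[(1R,2R)-1-hydroxy-1-(3,4,5-trimethoxyphenyl)propan-2-yl]oxy}-3,5-dimethoxyphenyl)prop-2-enoate F9. Reduction with i-Bu2AlH in CH2Cl2 at −78 °C gives (1R,2R)-2-{4-[(E)-3-hydroxyprop-1-en-1-yl]-2,6-dimethoxyphenoxy}-1-(3,4,5-trimethoxyphenyl)propan-1-ol F10. Selective silylation of the primary allylic hydroxyl (TBSCl 1.05 equiv, imidazole, CH2Cl2, −20 °C) gives 19.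

## Further compounds

F1 | step 4 | ethyl (R)-2-(4-bromo-2,6-dimethoxyphenoxy)propanoate | CCOC(=O)[C@@H](C)Oc1c(OC)cc(Br)cc1OC
F2 | step 4 | (R)-2-(4-bromo-2,6-dimethoxyphenoxy)propanal | C[C@@H](Oc1c(OC)cc(Br)cc1OC)C=O
F3 | step 4 | (1S,2R)-2-(4-bromo-2,6-dimethoxyphenoxy)-1-(3,4,5-trimethoxyphenyl)propan-1-ol | C[C@@H](Oc1c(OC)cc(Br)cc1OC)[C@@H](O)c1cc(OC)c(OC)c(OC)c1
F4 | step 4 | (1S,2R)-2-{4-[(E)-3-(tert-butyldimethylsilyloxy)prop-1-en-1-yl]-2,6-dimethoxyphenoxy}-1-(3,4,5-trimethoxyphenyl)propan-1-ol | C[C@@H](Oc1c(OC)cc(/C=C/CO[Si](C)(C)C(C)(C)C)cc1OC)[C@@H](O)c1cc(OC)c(OC)c(OC)c1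
F5 | step 7 | (S)-4-benzyl-3-[(2S,3R)-2-(4-bromo-2,6-dimethoxyphenoxy)-3-(tert-butyldimethylsilyloxy)-3-(3,4,5-trimethoxyphenyl)propanoyl]-1,3-oxazolidin-2-one | O=C1OC[C@H](Cc2ccccc2)N1C(=O)[C@@H](Oc1c(OC)cc(Br)cc1OC)[C@H](O[Si](C)(C)C(C)(C)C)c1cc(OC)c(OC)c(OC)c1
F6 | step 7 | (2R,3R)-2-(4-bromo-2,6-dimethoxyphenoxy)-3-(tert-butyldimethylsilyloxy)-3-(3,4,5-trimethoxyphenyl)propan-1-ol | OC[C@@H](Oc1c(OC)cc(Br)cc1OC)[C@H](O[Si](C)(C)C(C)(C)C)c1cc(OC)c(OC)c(OC)c1
F7 | step 7 | (2R,3R)-2-(4-bromo-2,6-dimethoxyphenoxy)-3-(tert-butyldimethylsilyloxy)-3-(3,4,5-trimethoxyphenyl)propyl 4-methylbenzenesulfonate | Cc1ccc(cc1)S(=O)(=O)OC[C@@H](Oc1c(OC)cc(Br)cc1OC)[C@H](O[Si](C)(C)C(C)(C)C)c1cc(OC)c(OC)c(OC)c1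
F8 | step 7 | [(1R,2R)-2-(4-bromo-2,6-dimethoxyphenoxy)-1-(3,4,5-trimethoxyphenyl)propoxy](tert-butyl)dimethylsilane | C[C@@H](Oc1c(OC)cc(Br)cc1OC)[C@H](O[Si](C)(C)C(C)(C)C)c1cc(OC)c(OC)c(OC)c1
F9 | step 10 | methyl (E)-3-(4-{[(1R,2R)-1-hydroxy-1-(3,4,5-trimethoxyphenyl)propan-2-yl]oxy}-3,5-dimethoxyphenyl)prop-2-enoate | C[C@@H](Oc1c(OC)cc(/C=C/C(=O)OC)cc1OC)[C@H](O)c1cc(OC)c(OC)c(OC)c1
F10 | step 10 | (1R,2R)-2-{4-[(E)-3-hydroxyprop-1-en-1-yl]-2,6-dimethoxyphenoxy}-1-(3,4,5-trimethoxyphenyl)propan-1-ol | C[C@@H](Oc1c(OC)cc(/C=C/CO)cc1OC)[C@H](O)c1cc(OC)c(OC)c(OC)c1
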